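I wanted to know how far the north flask gets by 21 min, with reagent the smaller charge, and how the starting rate at the west charge answers to each partner.

| setting | west | north-east | south | north |
|---|---|---|---|---|
| starting material | 0.0800 M | 0.0400 M | 0.0800 M | 0.0400 M |
| reagent | 0.0640 M | 0.0640 M | 0.190 M | 0.0210 M |
| time |  |  |  | 21 min |

| west run: time / min | west run: [target] / M | north-east run: time / min | north-east run: [target] / M | south run: time / min | south run: [target] / M |
|---|---|---|---|---|---|
| 0.84 | 0.0015 | 0.84 | 0.0011 | 0.84 | 0.0029 |
| 1.3 | 0.0036 | 1.3 | 0.0021 | 1.3 | 0.0036 |
| 2.1 | 0.0077 | 2.1 | 0.0047 | 2.1 | 0.0089 |
| 3.3 | 0.0148 | 3.3 | 0.0075 | 3.3 | 0.0164 |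
| 5.3 | 0.0259 | 5.3 | 0.0140 | 5.3 | 0.0270 |
| 8.4 | 0.0399 | 8.4 | 0.0214 | 8.4 | 0.0422 |
| 13 | 0.0511 | 13 | 0.0289 | 13 | 0.0605 |
| 21 | 0.0598 | 21 | 0.0356 | 21 | 0.0749 |

(scatter of a reading: 4 × 10⁻⁴ M)

- Overall: starting material + reagent -> target.
- Constant volume, constant temperature.
- A reading of a species includes what of it is bound.
- "The second partner" is reagent.
- An order is taken over about fifteen percent of the charge, up and down.

- the exponent of [reagent] in the starting rate at the charge of the west run (at the point where two percent of the starting material have become target)
- the exponent of [starting material] in the starting rate at the charge of the west run (at the point where two percent of the starting material have become target) (one fixed amount of target, the same in the runs compared)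
- target in the north run at 21 min, as a share of the starting material charged

Each target consumes one reagent, so in the north flask c(reagent) charged equals c(reagent) unused plus c(target). Reagent is the limiting reagent there, with 0.0210 M being smaller than the 0.0400 M of starting material. The share of starting material that the reagent charge can turn into target, 52.5% in the north flask, I call the reagent ceiling, c(reagent) charged over c(starting material) charged.

I took two extreme versions. In the first, the rate ignores reagent until the 0.0210 M is used. The north flask then follows the north-east flask, which has the same starting material and read 0.0214 M at 8.4 min, so this version stands at the ceiling by then. In the second, the rate is proportional to c(reagent), and reagent decays with one time constant. The north-east readings from 2.1 min to 5.3 min give a rate of 0.00291 M min⁻¹, and by the balance c(reagent) unused averaged about 0.0547 M over those readings, so the time constant is about 18.8 min, and this version reaches about 35.3% at 21 min. The south flask, with 2.97 times the reagent of the west flask, read only 1.04 times as much target at 5.3 min. I therefore placed the north flask in the upper part of that range, yet below the ceiling, since the rate has to fall as c(reagent) approaches zero.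

The forecast judged that “reagent is nearly saturating” and gave exponents of 0.17 for reagent and 0.6 for starting material, with 50% for the north flask.

The flask gave 0.33, 0.46 and 47.6%.

    starting material ⇌ intermediate (0.3540 min⁻¹, 0.2310 min⁻¹)
    intermediate + reagent → target (10.92 M⁻¹ min⁻¹)
    starting material + reagent + target → 2 target (37.26 M⁻² min⁻¹)
    starting material + reagent ⇌ idle substrate-reagent adduct, settled at all times (24.00 M⁻¹)

The north flask reached 90.7% of its ceiling, leaving 0.00194 M of reagent unconverted, free and adduct-bound counted together. The west flask, with a ceiling of 80.0%, read 74.7% at 21 min, also below its ceiling. The reagent exponent at the west charge is held down by the pairing of starting material and reagent to idle substrate-reagent adduct: it is 0.33 with the pairing and 0.53 in the same charge run without it.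

Readings and results stem from a simulated flask for substances that don't exist, noise included.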